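## Retrosynthetic overview

1. Numbering per half: O1, C2 (CMe2), C3 (CH–O), C4, C5, C6 (C–Me, ring fusion), C7 (CH–O, ring fusion), C8, C9, C10 (C(Me)–O), C11 (CH), C12 (bridge CH2); the half with the free 3-OH and the axial 10-OAc is primed. Last moves backwards: O3′ silyl ether, O10′ acetate, C10′–CH3 (equatorial methyl addition to a C10′ ketone gives the axial oxygen).
2. Key disconnection: the cyclohexanone ring C6′–C7′–C8′–C9′–C10′–C11′ is opened at C6′–C11′ and, in the same retro-step, the oxepane at O1′–C2′, to an acyclic (3′S,6′S,7′S)-bis-epoxide with a (Z)-C10′=C11′ silyl enol ether.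
3. Enabling feature: O1′ sits on C7′ beside the methyl-bearing quaternary C6′ (Me6′ anti to H7′) and on C2′ beside the C3′ carbinol, so oxepane and ring fusion are two epoxides in opened form. The oxygen on C7′ first closes the oxepane and then leaves C6′ as an epoxonium for C11′; C10′ one oxidation level up (ketone) makes C11′ the nucleophile.
4. Fragment union at C11′=C12′ by Horner–Wadsworth–Emmons reaction of a geranyl-derived β-ketophosphonate with the left-half aldehyde. The left half comes from a homofarnesic ester bis-epoxide by the same kind of cascade, ended by a γ-lactone (temporary ring O10–C12′ that fixes C10 and C11 and is opened again).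
5. Order of ring formation: left oxepane, left cyclohexane, temporary lactone (all step 4; lactone opened in step 5); then right oxepane and, last, right cyclohexane (step 12).

Key step: step 12

Assumption: the L-series Shi ketone (1,2:4,5-di-O-isopropylidene-β-L-erythro-2,3-hexodiulo-2,6-pyranose, enantiomer of the common D-fructose-derived catalyst) is taken as a purchasable catalyst; it gives S epoxides, which the 3S,6S,7S centres of both halves require.

## Route

Step 1
Reactants: 1 (2E,6E)-farnesyl chloride
Product: 3 (3E,7E)-homofarnesic acid, via farnesylbarium chloride 2 (not isolated)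
Conditions: BaI2, lithium biphenylide (LiC12H10), THF, rt (gives finely divided zerovalent barium); 1, −78 °C; CO2, −78 °C; 1 M HCl
Reagents that add atoms: barium metal made from BaI2, [Ba] (in 2 only); carbon dioxide, O=C=O
Why: Carboxylation of an allylic barium reagent, which takes up CO2 at the α-carbon without allylic transposition or E/Z scrambling, should give the β,γ-unsaturated acid with no stereocentre formed.

Step 2
Reactants: 3 (3E,7E)-homofarnesic acid
Product: 4 tert-butyl (3E,7E)-homofarnesoate
Conditions: O-tert-butyl-N,N′-diisopropylisourea, CH2Cl2, rt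
Reagents that add atoms: O-tert-butyl-N,N′-diisopropylisourea, CC(C)N=C(NC(C)C)OC(C)(C)C
Why: O-Alkylation of the acid by the isourea (neutral tert-butyl ester formation) avoids acid or base that would move the β,γ-alkene into conjugation or cyclise the triene.

Step 3
Reactants: 4 tert-butyl (3E,7E)-homofarnesoate
Product: 5 tert-butyl (3E,7S,8S,11S)-7,8:11,12-diepoxy-4,8,12-trimethyltridec-3-enoate
Conditions: L-series Shi ketone (30 mol %), Oxone (2KHSO5·KHSO4·K2SO4), K2CO3, Bu4NHSO4, MeCN/CH2(OMe)2/aq. Na2B4O7 buffer (pH 10.5), 0 °C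
Reagents that add atoms: potassium peroxymonosulfate (active part of Oxone), [K+].[O-]S(=O)(=O)OO
Why: Shi asymmetric epoxidation (chiral dioxirane, spiro transition state) should set C3, C6 and C7 all S under catalyst control on the two electron-rich trisubstituted alkenes, the alkene next to CH2CO2t-Bu being inductively deactivated like the allylic-acetate alkene of farnesyl acetate.

Step 4
Reactants: 5 bis-epoxy tert-butyl ester
Product: 7 left-half hydroxy lactone, via trimethylsilyl ether 6 (not isolated)
Conditions: Me3SiOTf, 2,6-di-tert-butyl-4-methylpyridine, CH2Cl2, −78 °C; then 1 M HCl, THF, 0 °C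
Reagents that add atoms: trimethylsilyl trifluoromethanesulfonate, C[Si](C)(C)OS(=O)(=O)C(F)(F)F (silyl group in 6 only, lost on work-up)
Why: Silyl-triflate-promoted epoxide-opening cascade (oxacyclisation, then cationic alkene cyclisation ended by lactonisation) in which the oxygen on C7 opens the silylated 2,3-epoxide at tertiary C2 (oxepane, C3 and C7 kept), the E-alkene opens the resulting epoxonium at C6 from the back through a chair (C6 inverted, trans ring fusion, C11 side chain equatorial) and the ester carbonyl traps C10 anti (equatorial oxygen, 10S) with loss of isobutene, after which dilute acid removes the O3 silyl group.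

Step 5
Reactants: 7 left-half hydroxy lactone
Product: 8 left-half dihydroxy Weinreb amide
Conditions: AlMe3, MeNH(OMe)·HCl, CH2Cl2, 0 °C → rt; aq. KNaC4H4O6
Reagents that add atoms: N,O-dimethylhydroxylamine hydrochloride, CNOC.Cl
Why: Aluminium-amide aminolysis of the lactone (Weinreb amide formation) opens the temporary ring at the acyl carbon, so C10 and C11 are untouched and C12′ stays at a level reducible to the aldehyde.

Step 6
Reactants: 8 left-half dihydroxy Weinreb amide
Product: 9 left-half diacetoxy Weinreb amide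
Conditions: Ac2O, DMAP, Et3N, CH2Cl2, 35 °C
Reagents that add atoms: acetic anhydride, CC(=O)OC(C)=O
Why: DMAP-catalysed acylation puts the two left-half acetates of the target on the secondary O3 and the equatorial tertiary O10 now, so they never need to be told apart from the right-half hydroxyls.

Step 7
Reactants: 9 left-half diacetoxy Weinreb amide
Product: 10 left-half diacetoxy aldehyde
Conditions: Cp2Zr(H)Cl, THF, rt; water
Reagents that add atoms: none
Why: Schwartz reduction of a tertiary amide (hydrozirconation of the amide carbonyl, collapse of the zirconated hemiaminal on work-up) gives the aldehyde and leaves esters such as the two acetates alone.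

Step 8
Reactants: 11 dimethyl (2-oxopropyl)phosphonate; 12 geranyl bromide
Product: 14 dimethyl [(5E)-6,10-dimethyl-2-oxoundeca-5,9-dien-1-yl]phosphonate, via phosphonate dianion 13 (not isolated)
Conditions: NaH, THF, 0 °C; n-BuLi, 0 °C; 12, 0 °C; 1 M HCl
Reagents that add atoms: sodium hydride, [Na+].[H-] and n-butyllithium, [Li]CCCC (counter-ions of 13 only)
Why: Alkylation of the 1,3-dianion of a β-ketophosphonate at its more basic terminal carbon (SN2 on the allylic bromide, E-alkene kept) gives the C11′ phosphonate of the right-half chain in one step.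

Step 9
Reactants: 10 left-half diacetoxy aldehyde; 14 β-ketophosphonate
Product: 15 (E)-enone (C11′=C12′, C10′ ketone, right-half diene chain)
Conditions: LiCl, i-Pr2NEt, MeCN, rt
Reagents that add atoms: none
Why: Horner–Wadsworth–Emmons olefination under Masamune–Roush conditions is mild enough for the acetates and the enolisable aldehyde and should give the (E)-enone, which fixes C10′ as the ketone and C11′=C12′ as the only site for later enol ether formation.

Step 10
Reactants: 15 (E)-enone
Product: 16 (3′S,6′S,7′S)-bis-epoxy enone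
Conditions: L-series Shi ketone (60 mol %), Oxone (2KHSO5·KHSO4·K2SO4), K2CO3, Bu4NHSO4, MeCN/CH2(OMe)2/aq. Na2B4O7 buffer (pH 10.5), 0 °C
Reagents that add atoms: potassium peroxymonosulfate (active part of Oxone), [K+].[O-]S(=O)(=O)OO
Why: Shi asymmetric epoxidation should epoxidise the two electron-rich trisubstituted alkenes with S configuration at C3′, C6′ and C7′ (catalyst control) while the electron-poor enone is left.

Step 11
Reactants: 16 bis-epoxy enone
Product: 17 (Z)-triethylsilyl enol ether (C10′=C11′)
Conditions: Et3SiH, RhCl(PPh3)3 (2 mol %), toluene, 50 °C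
Reagents that add atoms: triethylsilane, CC[SiH](CC)CC
Why: Rhodium-catalysed 1,4-hydrosilylation of the enone (hydride to C12′, silicon to oxygen through the s-cis enone) should give the enol ether regiodefined towards C11′, mainly as the Z isomer, with epoxides and acetates inert.

Step 12
Reactants: 17 (Z)-triethylsilyl enol ether bis-epoxide
Product: 19 tetracyclic C10′ ketone with O3′–SiEt3, via epoxonium triflate 18 (not isolated)
Conditions: Et3SiOTf (1.2 equiv), 2,6-di-tert-butyl-4-methylpyridine, CH2Cl2, −78 °C; aq. NaHCO3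
Reagents that add atoms: triethylsilyl trifluoromethanesulfonate, CC[Si](CC)(CC)OS(=O)(=O)C(F)(F)F (silyl group ends on O3′; triflate is the counter-ion of 18)
Why: Et3SiOTf silylates the terminal 2′,3′-epoxide, the oxygen of the 6′,7′-epoxide opens it at tertiary C2′ to close the oxepane as the bicyclic epoxonium ion 18, and C11′ of the enol ether then opens the epoxonium at tertiary C6′ from the back, closing the cyclohexanone while its silyl group leaves as Et3SiOTf. The closest known reaction type is the silyl-triflate-promoted tandem oxa- and carbacyclisation of 1,5-bis-epoxides ended by an enol silane, known for terminal enol silanes of bis-epoxy methyl ketones and giving this same trans-fused oxepane–cyclohexanone; here the nucleophilic enol carbon carries one more substituent. The oxepane closes in the 7-endo mode (O on C7′ to C2′, both carbons of the 2′,3′-epoxide in the ring) and the carbocycle closes last in the 6-endo mode with respect to the epoxonium and enol-endo with respect to the enol ether (C11′ to C6′). C3′ and C7′ keep the epoxide configuration because their C–O bonds are not broken, C6′ is inverted by the back-side attack so that its methyl and H7′ end up anti (trans ring fusion), and C11′ is set by the chair transition state in which the Z enol ether holds C12′ equatorial, which is also the thermodynamic arrangement next to the ketone. The step needs attack through C11′ and not C9′, secured by making the enol ether from the C11′=C12′ enone, and endo opening at C2′ and C6′, secured by the methyl groups that carry the positive charge there; the hindered base and −78 °C should keep the tertiary acetate intact.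

Step 13
Reactants: 19 tetracyclic C10′ ketone
Product: 20 (10′R) tertiary alcohol
Conditions: MeLi, CeCl3, THF, −78 °C; aq. NH4Cl
Reagents that add atoms: methyllithium, [Li]C
Why: Organocerium 1,2-addition (low basicity, ketone much faster than the hindered acetates at −78 °C) should occur by equatorial attack anti to the axial C6′ methyl that is 1,3 to the carbonyl, giving the axial hydroxyl and equatorial methyl of the 10′R centre.

Step 14
Reactants: 20 (10′R) tertiary alcohol
Product: 22 triacetate O3′-triethylsilyl ether, via lithium alkoxide 21 (not isolated)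
Conditions: LiN(SiMe3)2 (1.1 equiv), THF, −78 → 0 °C; AcCl, 0 °C
Reagents that add atoms: lithium hexamethyldisilazide, [Li+].C[Si](C)(C)[N-][Si](C)(C)C (lithium in 21 only); acetyl chloride, CC(Cl)=O
Why: Acylation of the preformed lithium alkoxide with acetyl chloride, the usual answer for tertiary alcohols too shielded for DMAP catalysis, should acetylate O10′ without touching the silyl ether or the two existing acetates.

Step 15
Reactants: 22 triacetate O3′-triethylsilyl ether
Product: 23 target CNP0169816.2
Conditions: HF·pyridine, pyridine/THF, 0 °C → rt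
Reagents that add atoms: none
Why: Fluoride-mediated desilylation with buffered HF·pyridine cleaves the O3′ triethylsilyl ether and leaves the secondary and both tertiary acetates.

## Compound list

1 | (2E,6E)-farnesyl chloride ((2E,6E)-1-chloro-3,7,11-trimethyldodeca-2,6,10-triene) | ClC/C=C(C)/CC/C=C(C)/CCC=C(C)C | starting material
2 | (2E,6E)-farnesylbarium chloride (not isolated) | Cl[Ba]C/C=C(C)/CC/C=C(C)/CCC=C(C)C | intermediate
3 | (3E,7E)-homofarnesic acid ((3E,7E)-4,8,12-trimethyltrideca-3,7,11-trienoic acid) | OC(=O)C/C=C(C)/CC/C=C(C)/CCC=C(C)C | intermediate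
4 | tert-butyl (3E,7E)-homofarnesoate | CC(C)(C)OC(=O)C/C=C(C)/CC/C=C(C)/CCC=C(C)C | intermediate
5 | tert-butyl (3E,7S,8S,11S)-7,8:11,12-diepoxy-4,8,12-trimethyltridec-3-enoate | CC(C)(C)OC(=O)C/C=C(C)/CC[C@@H]1O[C@@]1(C)CC[C@@H]1OC1(C)C | intermediate
6 | O3-trimethylsilyl ether of lactone 7 (not isolated) | C[Si](C)(C)O[C@H]1CC[C@]2(C)[C@H](CC[C@]3(C)OC(=O)C[C@@H]23)OC1(C)C | intermediate
7 | left-half hydroxy lactone: (3S,6S,7S,10S,11S) trans-fused 2,2,6,10-tetramethyl oxepane–cyclohexane, free 3-OH, trans γ-lactone O10–C12′(=O)–C12H2–C11 | O[C@H]1CC[C@]2(C)[C@H](CC[C@]3(C)OC(=O)C[C@@H]23)OC1(C)C | intermediate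
8 | left-half dihydroxy Weinreb amide (3-OH, 10-OH, C11–CH2–C(=O)N(OMe)Me) | O[C@H]1CC[C@]2(C)[C@H](CC[C@](C)(O)[C@H]2CC(=O)N(C)OC)OC1(C)C | intermediate
9 | left-half diacetoxy Weinreb amide (3-OAc, 10-OAc) | CC(=O)O[C@H]1CC[C@]2(C)[C@H](CC[C@](C)(OC(C)=O)[C@H]2CC(=O)N(C)OC)OC1(C)C | intermediate
10 | left-half diacetoxy aldehyde (C11–CH2–CHO, CHO = C12′) | CC(=O)O[C@H]1CC[C@]2(C)[C@H](CC[C@](C)(OC(C)=O)[C@H]2CC=O)OC1(C)C | intermediate
11 | dimethyl (2-oxopropyl)phosphonate | COP(=O)(OC)CC(C)=O | starting material
12 | geranyl bromide ((2E)-1-bromo-3,7-dimethylocta-2,6-diene) | BrC/C=C(C)/CCC=C(C)C | starting material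
13 | sodium lithium 1,3-dianion of 11 (not isolated) | COP(=O)(OC)[CH-]C(=O)[CH2-].[Na+].[Li+] | intermediate
14 | dimethyl [(5E)-6,10-dimethyl-2-oxoundeca-5,9-dien-1-yl]phosphonate | COP(=O)(OC)CC(=O)CC/C=C(C)/CCC=C(C)C | intermediate
15 | (E)-enone: left bicycle–C12H2–C12′H=C11′H–C10′(=O)–(CH2)2–CH=C(Me)–(CH2)2–CH=CMe2 | CC(=O)O[C@H]1CC[C@]2(C)[C@H](CC[C@](C)(OC(C)=O)[C@H]2C/C=C/C(=O)CC/C=C(C)/CCC=C(C)C)OC1(C)C | intermediate
16 | (3′S,6′S,7′S)-2′,3′:6′,7′-bis-epoxy enone | CC(=O)O[C@H]1CC[C@]2(C)[C@H](CC[C@](C)(OC(C)=O)[C@H]2C/C=C/C(=O)CC[C@@H]3O[C@@]3(C)CC[C@@H]3OC3(C)C)OC1(C)C | intermediate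
17 | (Z)-C10′=C11′ triethylsilyl enol ether of the bis-epoxy ketone | CC(=O)O[C@H]1CC[C@]2(C)[C@H](CC[C@](C)(OC(C)=O)[C@H]2CC/C=C(\O[Si](CC)(CC)CC)CC[C@@H]3O[C@@]3(C)CC[C@@H]3OC3(C)C)OC1(C)C | intermediate
18 | oxepane-fused epoxonium triflate (O1′ bonded to C2′, C6′ and C7′; O3′–SiEt3; enol ether intact; not isolated) | CC(=O)O[C@H]1CC[C@]2(C)[C@H](CC[C@](C)(OC(C)=O)[C@H]2CC/C=C(\O[Si](CC)(CC)CC)CC[C@@H]3[O+]4[C@@]3(C)CC[C@H](O[Si](CC)(CC)CC)C4(C)C)OC1(C)C.[O-]S(=O)(=O)C(F)(F)F | intermediate
19 | tetracyclic ketone: left half 3,10-diacetate; right half (3′S,6′S,7′S,11′S), C10′=O, O3′–SiEt3 | CC(=O)O[C@H]1CC[C@]2(C)[C@H](CC[C@](C)(OC(C)=O)[C@H]2CC[C@H]2[C@]3(C)CC[C@H](O[Si](CC)(CC)CC)C(C)(C)O[C@H]3CCC2=O)OC1(C)C | intermediate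
20 | (10′R) tertiary alcohol (axial 10′-OH, equatorial 10′-Me), O3′–SiEt3, left diacetate | CC(=O)O[C@H]1CC[C@]2(C)[C@H](CC[C@](C)(OC(C)=O)[C@H]2CC[C@H]2[C@]3(C)CC[C@H](O[Si](CC)(CC)CC)C(C)(C)O[C@H]3CC[C@@]2(C)O)OC1(C)C | intermediate
21 | lithium alkoxide of 20 (not isolated) | CC(=O)O[C@H]1CC[C@]2(C)[C@H](CC[C@](C)(OC(C)=O)[C@H]2CC[C@H]2[C@]3(C)CC[C@H](O[Si](CC)(CC)CC)C(C)(C)O[C@H]3CC[C@@]2(C)[O-])OC1(C)C.[Li+] | intermediate
22 | 3,10,10′-triacetate O3′-triethylsilyl ether | CC(=O)O[C@H]1CC[C@]2(C)[C@H](CC[C@](C)(OC(C)=O)[C@H]2CC[C@H]2[C@]3(C)CC[C@H](O[Si](CC)(CC)CC)C(C)(C)O[C@H]3CC[C@@]2(C)OC(C)=O)OC1(C)C | intermediate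
23 | CNP0169816.2: (3S,6S,7S,10S,11S,3′S,6′S,7′S,10′R,11′S) 3,10,10′-triacetate with free 3′-OH | CC(=O)O[C@H]1CC[C@]2(C)[C@H](CC[C@](C)(OC(C)=O)[C@H]2CC[C@H]2[C@]3(C)CC[C@H](O)C(C)(C)O[C@H]3CC[C@@]2(C)OC(C)=O)OC1(C)C | target

## Step count and risks

Total step count: 15. Longest linear sequence: 14 steps (steps 1–7 and 9–15; step 8 is the one-step side branch).

**Step 12 (key cascade).** Possible failure: protodesilylation of the enol ether to the ketone, or attack on the activated inner epoxide before the oxepane has closed, so that the cascade stalls or the order of ring closure is scrambled. Fallback with a different terminating nucleophile, setting out from 17 and coming back at 19: fluoride-induced triflation (CsF, PhNTf2, DME, rt) keeps the position and geometry of the enol double bond and would give the (Z)-enol triflate F1. Negishi coupling with (triethylsilyl)methylzinc chloride (Pd(PPh3)4, THF, 50 °C) would give the (Z)-allylsilane F2. The same Et3SiOTf/2,6-di-tert-butyl-4-methylpyridine treatment would then end the epoxide-opening cascade with an allylsilane, which is more nucleophilic and cannot be hydrolysed, C11′ again closing the carbocycle last, to give the C10′-methylene tetracycle F3. Ozonolysis (O3, CH2Cl2/MeOH, −78 °C; Me2S) returns ketone 19.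

**Step 4 (left-half cascade).** Possible failure: loss of a proton from the C10 cation (elimination to alkenes) competing with capture by the weakly nucleophilic ester carbonyl. Fallback with a tertiary amide as terminating group, setting out from 3 and coming back at 7: amide coupling (MeNH(OMe)·HCl, EDC·HCl, N-methylmorpholine, CH2Cl2) would give the homofarnesic Weinreb amide F4, and Shi epoxidation as in step 3 the bis-epoxy amide F5. The Me3SiOTf cascade would then be ended by the much more nucleophilic amide oxygen, giving the cyclic iminium ether triflate F6. Its hydrolysis in the acidic work-up (1 M HCl, THF) releases the amine and the silyl group and gives hydroxy lactone 7.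

**Step 14 (acetylation of the axial tertiary O10′).** Possible failure: incomplete acylation of an alkoxide shielded by the 1,3-diaxial C6′ methyl, or elimination of the tertiary oxygen. Fallback with a protecting-group change that allows Lewis-acid-catalysed acetylation, setting out from 20 and coming back at 23: HF·pyridine would remove the silyl ether to give the 3′,10′-diol F7. Chloroacetyl chloride/pyridine (CH2Cl2, −20 °C) would acylate only the secondary O3′ to give the chloroacetate F8. Ac2O with catalytic Sc(OTf)3 (MeCN, −20 °C) would acetylate the tertiary O10′ to give the chloroacetate triacetate F9. Thiourea/NaHCO3 (EtOH, 50 °C) removes the chloroacetate selectively and gives target 23.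

## Further compounds

F1 | step 12 | (Z)-C10′=C11′ enol triflate of the bis-epoxy ketone | CC(=O)O[C@H]1CC[C@]2(C)[C@H](CC[C@](C)(OC(C)=O)[C@H]2CC/C=C(\OS(=O)(=O)C(F)(F)F)CC[C@@H]3O[C@@]3(C)CC[C@@H]3OC3(C)C)OC1(C)C
F2 | step 12 | (Z)-allylsilane (C10′ bears CH2SiEt3, C10′=C11′) bis-epoxide | CC(=O)O[C@H]1CC[C@]2(C)[C@H](CC[C@](C)(OC(C)=O)[C@H]2CC/C=C(\C[Si](CC)(CC)CC)CC[C@@H]3O[C@@]3(C)CC[C@@H]3OC3(C)C)OC1(C)C
F3 | step 12 | C10′-methylene tetracycle with O3′–SiEt3 | CC(=O)O[C@H]1CC[C@]2(C)[C@H](CC[C@](C)(OC(C)=O)[C@H]2CC[C@H]2[C@]3(C)CC[C@H](O[Si](CC)(CC)CC)C(C)(C)O[C@H]3CCC2=C)OC1(C)C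
F4 | step 4 | (3E,7E)-N-methoxy-N-methylhomofarnesamide | CON(C)C(=O)C/C=C(C)/CC/C=C(C)/CCC=C(C)C
F5 | step 4 | (3E,7S,8S,11S)-7,8:11,12-diepoxy-N-methoxy-N,4,8,12-tetramethyltridec-3-enamide | CON(C)C(=O)C/C=C(C)/CC[C@@H]1O[C@@]1(C)CC[C@@H]1OC1(C)C
F6 | step 4 | cyclic iminium ether triflate of the left-half tricycle (O10–C12′(=N+(OMe)Me), O3–SiMe3) | C[Si](C)(C)O[C@H]1CC[C@]2(C)[C@H](CC[C@]3(C)OC(=[N+](C)OC)C[C@@H]23)OC1(C)C.[O-]S(=O)(=O)C(F)(F)F
F7 | step 14 | 3′,10′-diol (left diacetate) | CC(=O)O[C@H]1CC[C@]2(C)[C@H](CC[C@](C)(OC(C)=O)[C@H]2CC[C@H]2[C@]3(C)CC[C@H](O)C(C)(C)O[C@H]3CC[C@@]2(C)O)OC1(C)C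
F8 | step 14 | 3′-chloroacetate 10′-alcohol | CC(=O)O[C@H]1CC[C@]2(C)[C@H](CC[C@](C)(OC(C)=O)[C@H]2CC[C@H]2[C@]3(C)CC[C@H](OC(=O)CCl)C(C)(C)O[C@H]3CC[C@@]2(C)O)OC1(C)C
F9 | step 14 | 3′-chloroacetate 3,10,10′-triacetate | CC(=O)O[C@H]1CC[C@]2(C)[C@H](CC[C@](C)(OC(C)=O)[C@H]2CC[C@H]2[C@]3(C)CC[C@H](OC(=O)CCl)C(C)(C)O[C@H]3CC[C@@]2(C)OC(C)=O)OC1(C)C
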